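**Retrosynthetic overview**
1. Target ⇒ aryl pivalate 17 ⇒ C1'–C2' bond: (E)-alkenylalane (Zr-catalysed methylalumination of terminal alkyne 12) + benzylic bromide 15 (two steps from 4-methoxy-2,6-dimethylphenol).
2. 12 ⇒ C4'–C5' bond: catalytic asymmetric propargylation of hydroxy-enal 10 (sets C5').
3. 10 ⇒ 8-hydroxyfarnesol 9 ⇒ key C12'–C13' bond: chiral d3 homoenolate (titanated 1-methylallyl carbamate) + enal 2 (sets C12'); Ni/MeMgBr then turns the enol carbamate into the prenyl end.
4. 2 ⇒ geranyl acetate by allylic oxidation.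
5. No ring is formed; the benzene ring is bought.

Target stereochemistry read from the SMILES: 2E, 5R, 6E, 10E, 12R (chain numbered from the benzylic carbon C1').

Assumption: lithiation of 4 is taken to go with retention and the Li→Ti exchange with Ti(OiPr)4 with inversion (the usual course for lithiated allyl carbamates, recalled but not checked for this α-methyl/TMEDA case); the enantiomer of but-3-en-2-ol used in Step 2 is chosen to deliver the (8R) carbinol 7.

**Step 1**
Reactants: 1 geranyl acetate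
Product: 2 (2E,6E)-3,7-dimethyl-8-oxoocta-2,6-dien-1-yl acetate
Conditions: SeO2 (1.1 equiv), 95% EtOH, reflux, 2 h
Reagents that add atoms: selenium dioxide, O=[Se]=O
Why: Riley allylic oxidation (ene reaction, then [2,3]-sigmatropic shift) attacks the (E)-methyl of the electron-rich distal alkene, spares the acetate-deactivated 2,3-alkene, and gives the (E)-enal.

**Step 2**
Reactants: 3 but-3-en-2-ol
Product: 4 but-3-en-2-yl N,N-diisopropylcarbamate
Conditions: NaH, THF, 0 °C; iPr2NCOCl, reflux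
Reagents that add atoms: N,N-diisopropylcarbamoyl chloride, CC(C)N(C(C)C)C(Cl)=O
Why: O-acylation of the alkoxide (acyl substitution) does not touch the C–O stereocentre, so its configuration is kept.

**Step 3**
Reactants: 4 but-3-en-2-yl N,N-diisopropylcarbamate (1.4 equiv) of the required handedness; 2 (2E,6E)-3,7-dimethyl-8-oxoocta-2,6-dien-1-yl acetate
Product: 7 (2E,6E,8R,10Z)-11-[(diisopropylcarbamoyl)oxy]-8-hydroxy-3,7-dimethyldodeca-2,6,10-trien-1-yl acetate, via lithiated carbamate 5 (not isolated), via allyltitanium triisopropoxide 6 (not isolated)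
Conditions: n-BuLi, TMEDA, Et2O/hexane, −78 °C, 1 h; Ti(OiPr)4 (4 equiv), −78 °C, 1 h; 2, −78 → −40 °C; cold 2 M HCl
Reagents that add atoms: none
Why: Hoppe homoaldol reaction: the metalated carbamate is a d3 homoenolate whose γ-carbon (a β-carbonyl position, normally electrophilic) attacks the aldehyde carbon through a Zimmerman–Traxler chair (OCb axial, alkenyl equatorial), and the titanium-bearing centre is transferred to the (8R) carbinol and the (Z)-enol carbamate (= C12' of the target).

**Step 4**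
Reactants: 7 (2E,6E,8R,10Z)-11-[(diisopropylcarbamoyl)oxy]-8-hydroxy-3,7-dimethyldodeca-2,6,10-trien-1-yl acetate
Product: 9 (2E,6E,8R)-3,7,11-trimethyldodeca-2,6,10-triene-1,8-diol, via magnesium dialkoxide 8 (not isolated)
Conditions: MeMgBr (8 equiv), Et2O, 0 °C, 30 min; then Ni(acac)2 (10 mol %), 0 °C → rt, 16 h; aq NH4Cl
Reagents that add atoms: methylmagnesium bromide, C[Mg]Br
Why: The Grignard first cleaves the acetate, then Ni(0)-catalysed Kumada-type C–O cross-coupling of the enol carbamate replaces OCb by methyl to give the isopropylidene end (geometry irrelevant); the carbinol centre is not involved.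

**Step 5**
Reactants: 9 (2E,6E,8R)-3,7,11-trimethyldodeca-2,6,10-triene-1,8-diol
Product: 10 (2E,6E,8R)-8-hydroxy-3,7,11-trimethyldodeca-2,6,10-trienal
Conditions: TEMPO (10 mol %), PhI(OAc)2 (1.1 equiv), CH2Cl2, 0 °C → rt
Reagents that add atoms: none
Why: Oxoammonium (TEMPO/BAIB) oxidation is selective for the primary allylic alcohol over the hindered secondary one and does not isomerise the 2E alkene.

**Step 6**
Reactants: 10 (2E,6E,8R)-8-hydroxy-3,7,11-trimethyldodeca-2,6,10-trienal; 11 allenylboronic acid pinacol ester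
Product: 12 (4R,5E,9E,11R)-6,10,14-trimethylpentadeca-5,9,13-trien-1-yne-4,11-diol
Conditions: (R)-TRIP (10 mol %), 4 Å MS, toluene, −20 °C, 72 h
Reagents that add atoms: none
Why: Chiral phosphoric acid-catalysed propargylation (allenylboration, SE2', closed six-membered transition state) is catalyst-controlled; (R)-TRIP directs Re-face attack as in its allylborations, giving the (4R) carbinol (= C5') independent of the remote centre.

**Step 7**
Reactants: 13 4-methoxy-2,6-dimethylphenol
Product: 14 4-methoxy-2,6-dimethylphenyl pivalate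
Conditions: PivCl, Et3N, DMAP (cat.), CH2Cl2, 0 °C → rt
Reagents that add atoms: pivaloyl chloride, CC(C)(C)C(Cl)=O
Why: DMAP-catalysed O-acylation; the pivalate deactivates the ring for Step 8 and resists alanes in Step 9.

**Step 8**
Reactants: 14 4-methoxy-2,6-dimethylphenyl pivalate
Product: 15 2-(bromomethyl)-4-methoxy-6-methylphenyl pivalate
Conditions: NBS (1.0 equiv), AIBN (5 mol %), PhCF3, 85 °C, hν
Reagents that add atoms: N-bromosuccinimide, O=C1CCC(=O)N1Br
Why: Wohl–Ziegler radical bromination of one of two equivalent benzylic methyls; the ester-deactivated ring and flanked ring positions disfavour nuclear bromination, and one equivalent limits dibromination.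

**Step 9**
Reactants: 12 (4R,5E,9E,11R)-6,10,14-trimethylpentadeca-5,9,13-trien-1-yne-4,11-diol; 15 2-(bromomethyl)-4-methoxy-6-methylphenyl pivalate (1.3 equiv)
Product: 17 2-[(2E,5R,6E,10E,12R)-5,12-dihydroxy-3,7,11,15-tetramethylhexadeca-2,6,10,14-tetraen-1-yl]-4-methoxy-6-methylphenyl pivalate, via alkenylalane 16 (not isolated)
Conditions: AlMe3 (5 equiv), Cp2ZrCl2 (0.5 equiv), (CH2Cl)2, 0 °C → rt; volatiles removed; THF, 15, Pd(PPh3)4 (5 mol %), rt; aq Rochelle salt
Reagents that add atoms: trimethylaluminium, C[Al](C)C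
Why: Negishi Zr-catalysed syn-carboalumination puts methyl on the internal and Al on the terminal alkyne carbon (OH groups masked as Al alkoxides), and Pd-catalysed coupling of the alkenylalane with the benzylic bromide proceeds with retention, fixing the 2E alkene.

**Step 10**
Reactants: 17 2-[(2E,5R,6E,10E,12R)-5,12-dihydroxy-3,7,11,15-tetramethylhexadeca-2,6,10,14-tetraen-1-yl]-4-methoxy-6-methylphenyl pivalate
Product: 18 2-[(2E,5R,6E,10E,12R)-5,12-dihydroxy-3,7,11,15-tetramethylhexadeca-2,6,10,14-tetraen-1-yl]-4-methoxy-6-methylphenol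
Conditions: K2CO3, MeOH (degassed), 40 °C, Ar; aq NH4Cl
Reagents that add atoms: none
Why: Base-mediated methanolysis (transesterification) of the aryl ester; the allylic alcohols, alkenes and both stereocentres are untouched.

**Compound list**
1 | geranyl acetate, (2E)-3,7-dimethylocta-2,6-dien-1-yl acetate | CC(=O)OC/C=C(\C)CCC=C(C)C | starting material
2 | (2E,6E)-3,7-dimethyl-8-oxoocta-2,6-dien-1-yl acetate | CC(=O)OC/C=C(\C)CC/C=C(\C)C=O | intermediate
3 | but-3-en-2-ol (one enantiomer; configuration of 3–6 not encoded in the SMILES) | CC(O)C=C | starting material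
4 | but-3-en-2-yl N,N-diisopropylcarbamate | CC(OC(=O)N(C(C)C)C(C)C)C=C | intermediate
5 | 2-lithiobut-3-en-2-yl N,N-diisopropylcarbamate (TMEDA complex; Li in the place of H) | CC([Li])(OC(=O)N(C(C)C)C(C)C)C=C | intermediate
6 | 2-(triisopropoxytitanio)but-3-en-2-yl N,N-diisopropylcarbamate (Ti on the face opposite to Li) | CC([Ti](OC(C)C)(OC(C)C)OC(C)C)(OC(=O)N(C(C)C)C(C)C)C=C | intermediate
7 | (2E,6E,8R,10Z)-11-[(diisopropylcarbamoyl)oxy]-8-hydroxy-3,7-dimethyldodeca-2,6,10-trien-1-yl acetate | CC(=O)OC/C=C(\C)CC/C=C(\C)[C@H](O)C/C=C(/C)OC(=O)N(C(C)C)C(C)C | intermediate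
8 | bis(bromomagnesium) alkoxide of the deacetylated enol carbamate | Br[Mg]OC/C=C(\C)CC/C=C(\C)[C@H](O[Mg]Br)C/C=C(/C)OC(=O)N(C(C)C)C(C)C | intermediate
9 | (2E,6E,8R)-3,7,11-trimethyldodeca-2,6,10-triene-1,8-diol | OC/C=C(\C)CC/C=C(\C)[C@H](O)CC=C(C)C | intermediate
10 | (2E,6E,8R)-8-hydroxy-3,7,11-trimethyldodeca-2,6,10-trienal | O=C/C=C(\C)CC/C=C(\C)[C@H](O)CC=C(C)C | intermediate
11 | allenylboronic acid pinacol ester | C=C=CB1OC(C)(C)C(C)(C)O1 | starting material
12 | (4R,5E,9E,11R)-6,10,14-trimethylpentadeca-5,9,13-trien-1-yne-4,11-diol | C#CC[C@@H](O)/C=C(\C)CC/C=C(\C)[C@H](O)CC=C(C)C | intermediate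
13 | 4-methoxy-2,6-dimethylphenol | COc1cc(C)c(O)c(C)c1 | starting material
14 | 4-methoxy-2,6-dimethylphenyl pivalate | COc1cc(C)c(OC(=O)C(C)(C)C)c(C)c1 | intermediate
15 | 2-(bromomethyl)-4-methoxy-6-methylphenyl pivalate | COc1cc(C)c(OC(=O)C(C)(C)C)c(CBr)c1 | intermediate
16 | (E)-alkenyl(dimethyl)alane of 12, both hydroxyls as dimethylaluminium alkoxides | C[Al](C)/C=C(\C)C[C@@H](O[Al](C)C)/C=C(\C)CC/C=C(\C)[C@H](O[Al](C)C)CC=C(C)C | intermediate
17 | 2-[(2E,5R,6E,10E,12R)-5,12-dihydroxy-3,7,11,15-tetramethylhexadeca-2,6,10,14-tetraen-1-yl]-4-methoxy-6-methylphenyl pivalate | COc1cc(C)c(OC(=O)C(C)(C)C)c(C/C=C(\C)C[C@@H](O)/C=C(\C)CC/C=C(\C)[C@H](O)CC=C(C)C)c1 | intermediate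
18 | 2-[(2E,5R,6E,10E,12R)-5,12-dihydroxy-3,7,11,15-tetramethylhexadeca-2,6,10,14-tetraen-1-yl]-4-methoxy-6-methylphenol | COc1cc(C)c(O)c(C/C=C(\C)C[C@@H](O)/C=C(\C)CC/C=C(\C)[C@H](O)CC=C(C)C)c1 | target

**Totals**
Total steps: 10. Longest linear sequence: 7 (steps 1, 3, 4, 5, 6, 9, 10 from geranyl acetate).

**Three steps most likely to fail**

Step 3 (homoaldol). The risks are incomplete chirality transfer and partial loss of the acetate to excess Ti(OiPr)4. The fallback sets out from 1 and comes back at 9, and builds the same carbinol from an α-oxy carbanion and an alkenylboronate instead. Selective ozonolysis of the distal alkene of 1 (O3, pyridine, CH2Cl2, −78 °C; Me2S) gives (2E)-3-methyl-6-oxohex-2-en-1-yl acetate F1. A boron-Wittig reaction with 1,1-bis(pinacolboryl)ethane and LiTMP (THF, −78 °C) gives (2E,6Z)-3-methyl-7-(pinacolboryl)octa-2,6-dien-1-yl acetate F2. Separately, 4-methylpent-3-en-1-ol is carbamoylated to 4-methylpent-3-en-1-yl N,N-diisopropylcarbamate F3. s-BuLi/(−)-sparteine (Et2O, −78 °C) converts it into the (S)-α-lithiated carbamate F4. Addition of F2 and warming with MgBr2·OEt2 triggers the 1,2-metallate shift (alkenyl migrates with retention of geometry, inversion at carbon) to the allylic boronic ester (2E,6E,8R)-3,7,11-trimethyl-8-(pinacolboryl)dodeca-2,6,10-trien-1-yl acetate F5. NaOH/H2O2 oxidises C–B with retention and removes the acetate, giving 9. This route skips steps 3 and 4.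

Step 4 (Ni coupling). The risks are slow oxidative addition at the trisubstituted enol carbamate and Ni-catalysed substitution of the allylic magnesium alkoxides by MeMgBr. The fallback sets out from 2 and comes back at 9, replacing the homoenolate/C–O coupling pair by allylation and olefin metathesis. B-allyldiisopinocampheylborane prepared from (−)-α-pinene (Re-face selective; Et2O, −78 °C, diethanolamine work-up) gives (2E,6E,8R)-8-hydroxy-3,7-dimethylundeca-2,6,10-trien-1-yl acetate F6. Cross-metathesis of its terminal vinyl group with 2-methyl-2-butene (Grubbs II, neat, 40 °C; the trisubstituted alkenes do not react) gives (2E,6E,8R)-8-hydroxy-3,7,11-trimethyldodeca-2,6,10-trien-1-yl acetate F7. K2CO3/MeOH then gives 9.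

Step 9 (carboalumination/benzylation on the unprotected diol). The risks are Lewis-acid ionisation of the allylic aluminium alkoxides, a chelated alane that transmetalates slowly, and methyl transfer to 15. The fallback sets out from 12 and comes back at 17, using carboboration and Suzuki coupling. TESCl/imidazole gives the bis(triethylsilyl) ether of 12 F8. Cu-catalysed syn-methylboration (CuCl, Xantphos, B2pin2, MeI, NaOtBu, THF) gives the (E)-alkenyl pinacol boronate F9, with B on the terminal and Me on the internal carbon. Suzuki–Miyaura coupling with 15 (Pd(dppf)Cl2, K3PO4, THF/H2O, 50 °C) gives the bis(triethylsilyl) ether of 17 F10. TBAF/AcOH (THF, 0 °C) gives 17.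

**Further compounds**
F1 | step 3 | (2E)-3-methyl-6-oxohex-2-en-1-yl acetate | CC(=O)OC/C=C(\C)CCC=O
F2 | step 3 | (2E,6Z)-3-methyl-7-(4,4,5,5-tetramethyl-1,3,2-dioxaborolan-2-yl)octa-2,6-dien-1-yl acetate | CC(=O)OC/C=C(\C)CC/C=C(\C)B1OC(C)(C)C(C)(C)O1
F3 | step 3 | 4-methylpent-3-en-1-yl N,N-diisopropylcarbamate | CC(C)=CCCOC(=O)N(C(C)C)C(C)C
F4 | step 3 | (S)-1-lithio-4-methylpent-3-en-1-yl N,N-diisopropylcarbamate | [Li][C@@H](CC=C(C)C)OC(=O)N(C(C)C)C(C)C
F5 | step 3 | (2E,6E,8R)-3,7,11-trimethyl-8-(4,4,5,5-tetramethyl-1,3,2-dioxaborolan-2-yl)dodeca-2,6,10-trien-1-yl acetate | CC(=O)OC/C=C(\C)CC/C=C(\C)[C@H](B1OC(C)(C)C(C)(C)O1)CC=C(C)C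
F6 | step 4 | (2E,6E,8R)-8-hydroxy-3,7-dimethylundeca-2,6,10-trien-1-yl acetate | CC(=O)OC/C=C(\C)CC/C=C(\C)[C@H](O)CC=C
F7 | step 4 | (2E,6E,8R)-8-hydroxy-3,7,11-trimethyldodeca-2,6,10-trien-1-yl acetate | CC(=O)OC/C=C(\C)CC/C=C(\C)[C@H](O)CC=C(C)C
F8 | step 9 | (4R,5E,9E,11R)-6,10,14-trimethyl-4,11-bis(triethylsilyloxy)pentadeca-5,9,13-trien-1-yne | C#CC[C@@H](O[Si](CC)(CC)CC)/C=C(\C)CC/C=C(\C)[C@H](O[Si](CC)(CC)CC)CC=C(C)C
F9 | step 9 | (1E,4R,5E,9E,11R)-alkenyl pinacol boronate from methylboration of F8 | CC1(C)OB(/C=C(\C)C[C@@H](O[Si](CC)(CC)CC)/C=C(\C)CC/C=C(\C)[C@H](O[Si](CC)(CC)CC)CC=C(C)C)OC1(C)C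
F10 | step 9 | 5,12-bis(triethylsilyl) ether of 17 | COc1cc(C)c(OC(=O)C(C)(C)C)c(C/C=C(\C)C[C@@H](O[Si](CC)(CC)CC)/C=C(\C)CC/C=C(\C)[C@H](O[Si](CC)(CC)CC)CC=C(C)C)c1
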